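The disconnection cuts the benzene ring at C1-C6 and C5-C6: C6-H leaves as a one-carbon unit and oxygen takes its place, giving a 4-pyranone. The feature exploited is the contiguous array on the arene: ester carbon C7 on C1, oxygen on C2, oxygen on C3. A 3-oxy-4-oxo-4H-pyran-2-carboxylate carries the same three groups on adjacent carbons, so only its ring oxygen is wrong. O-Silylation to a pyrylium cation, then Ph3P=CH2, should exchange that oxygen for CH in one operation, forming both C-C bonds and the aromatic ring. The precursor is the docosyl ester of the 3-O-benzyl pyranone acid.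

Key step: step 2

Assumption: acid 1 is bought. It is a bulk, maltol-derived catalogue intermediate, which spares the O-benzylation and the two-stage oxidation of the methyl group.

Numbering: ring atoms carry the target numbers in all compounds. C1 bears the ester, C2 the benzyloxy group, C3 the carbonyl or silyloxy oxygen, and C4 and C5 bear hydrogen. The pyran oxygen stands where C6 will be. The target has no stereocentre.

**Step 1**
Reactants: 1 3-(benzyloxy)-4-oxo-4H-pyran-2-carboxylic acid; 2 1-docosanol
Product: 3 docosyl 3-(benzyloxy)-4-oxo-4H-pyran-2-carboxylate
Conditions: DCC (1.1 equiv), DMAP (0.1 equiv), CH2Cl2, rt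
Reagents that add atoms: none
Why: Steglich esterification, in which carbodiimide activation and DMAP acyl transfer deliver the acid to an unhindered primary alcohol under neutral conditions that leave the base- and amine-sensitive pyranone ring and the benzyl ether untouched.

**Step 2**
Reactants: 3 docosyl 3-(benzyloxy)-4-oxo-4H-pyran-2-carboxylate; 4 methyltriphenylphosphonium bromide
Product: 9 docosyl 2-(benzyloxy)-3-[(tert-butyldimethylsilyl)oxy]benzoate, via methylenetriphenylphosphorane 5 (not isolated), via 4-silyloxypyrylium triflate 6 (not isolated), via 2H-pyran phosphonium triflate 7 (not isolated), via open-chain keto ester ylide 8 (not isolated)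
Conditions: 3, TBSOTf (1.0 equiv), CH2Cl2, rt; cool to -40 °C; slow addition of the clear, KBr-free supernatant of 5 (2.0 equiv; from 4 and KN(SiMe3)2, toluene, rt); -40 °C to rt, then 40 °C
Reagents that add atoms: tert-butyldimethylsilyl triflate, CC(C)(C)[Si](C)(C)OS(=O)(=O)C(F)(F)F; reactant 4, C[P+](c1ccccc1)(c1ccccc1)c1ccccc1.[Br-], supplies the C6 carbon
Why: Proposed new method: TBSOTf silylates the carbonyl oxygen on C3 of 3 and so turns the ring into the aromatic cation 6; ylide 5 adds to the unsubstituted α-carbon C5 (new C5-C6 bond) to give the racemic 2H-pyran 7, a second equivalent of 5 takes a P-CH2 proton, and oxa-6π electrocyclic opening of the O-C5 bond exposes C1 as an α-keto ester carbonyl in the conjugated ylide 8. The benzene ring then closes by intramolecular Wittig olefination, a 6-exo-trig attack of the ylide carbon C6 on the C1 ketone followed by collapse of the oxaphosphetane (new C1-C6 bond), with loss of Ph3PO and aromatisation as driving forces. The closest known reaction types are the benzene synthesis from 2,4,6-trisubstituted pyrylium salts and alkylidenephosphoranes, the α-addition of carbon nucleophiles to 4-silyloxypyrylium and 4-silyloxybenzopyrylium triflates, and the exchange of the ring oxygen of such pyranone esters for nitrogen by primary amines, which follows the same addition, ring-opening and reclosure course. No stereocentre remains in 9: the sp3 carbon of 7 is erased on ring opening, and the C4=C5 geometry of 8, which has to be Z for closure, can equilibrate through the delocalised ylide and the reversible pyran opening while only the Z form is drained. The step needs attack at an α-carbon in preference to C3, silicon and the ester carbonyl, which the positive charge of the ring, the tert-butyl group on silicon, the screening of C3 by its silyloxy group and the neighbouring benzyloxy group, the halide-free ylide (no bromide to strip the silyl group) and the slow addition of just two equivalents of ylide to the cation (no free ylide left for the keto ester) should secure. A choice between the two α-carbons is not needed, because addition at C1 would open the ring to a C5 aldehyde and close to the same arene, and the benzyl cap on O2 keeps base from diverting the cation into an oxidopyrylium dipole.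

**Step 3**
Reactants: 9 docosyl 2-(benzyloxy)-3-[(tert-butyldimethylsilyl)oxy]benzoate
Product: 10 docosyl 2-(benzyloxy)-3-hydroxybenzoate
Conditions: Bu4NF (1.1 equiv), AcOH (1.1 equiv), THF, 0 °C to rt
Reagents that add atoms: none
Why: Fluoride-mediated cleavage of an aryl silyl ether (strong Si-F bond, good phenoxide leaving group), buffered with acetic acid so that the medium stays non-basic and the docosyl ester and the benzyl ether are kept.

**Step 4**
Reactants: 10 docosyl 2-(benzyloxy)-3-hydroxybenzoate
Product: 11 Gentiside J (docosyl 2,3-dihydroxybenzoate)
Conditions: H2 (1 atm), 10% Pd/C, THF/EtOAc, 30 °C; filtration under argon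
Reagents that add atoms: none
Why: Catalytic hydrogenolysis of an aryl benzyl ether over Pd/C under neutral conditions, which touches neither the ester nor the arene and frees the oxidation-prone catechol only in the last, base-free operation.

**Compound list**
1 | 3-(benzyloxy)-4-oxo-4H-pyran-2-carboxylic acid | OC(=O)C1=C(OCc2ccccc2)C(=O)C=CO1 | starting material
2 | 1-docosanol | CCCCCCCCCCCCCCCCCCCCCCO | starting material
3 | docosyl 3-(benzyloxy)-4-oxo-4H-pyran-2-carboxylate | CCCCCCCCCCCCCCCCCCCCCCOC(=O)C1=C(OCc2ccccc2)C(=O)C=CO1 | intermediate
4 | methyltriphenylphosphonium bromide | C[P+](c1ccccc1)(c1ccccc1)c1ccccc1.[Br-] | starting material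
5 | methylenetriphenylphosphorane | C=P(c1ccccc1)(c1ccccc1)c1ccccc1 | intermediate (not isolated)
6 | 3-(benzyloxy)-4-[(tert-butyldimethylsilyl)oxy]-2-[(docosyloxy)carbonyl]pyrylium trifluoromethanesulfonate | CCCCCCCCCCCCCCCCCCCCCCOC(=O)c1[o+]ccc(O[Si](C)(C)C(C)(C)C)c1OCc1ccccc1.[O-]S(=O)(=O)C(F)(F)F | intermediate (not isolated)
7 | ({5-(benzyloxy)-4-[(tert-butyldimethylsilyl)oxy]-6-[(docosyloxy)carbonyl]-2H-pyran-2-yl}methyl)triphenylphosphonium trifluoromethanesulfonate, racemic | CCCCCCCCCCCCCCCCCCCCCCOC(=O)C1=C(OCc2ccccc2)C(O[Si](C)(C)C(C)(C)C)=CC(C[P+](c2ccccc2)(c2ccccc2)c2ccccc2)O1.[O-]S(=O)(=O)C(F)(F)F | intermediate (not isolated)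
8 | docosyl (3Z,5Z)-3-(benzyloxy)-4-[(tert-butyldimethylsilyl)oxy]-2-oxo-7-(triphenyl-λ5-phosphanylidene)hepta-3,5-dienoate (geometry shown is the one that closes) | CCCCCCCCCCCCCCCCCCCCCCOC(=O)C(=O)/C(OCc1ccccc1)=C(O[Si](C)(C)C(C)(C)C)\C=C/C=P(c1ccccc1)(c1ccccc1)c1ccccc1 | intermediate (not isolated)
9 | docosyl 2-(benzyloxy)-3-[(tert-butyldimethylsilyl)oxy]benzoate | CCCCCCCCCCCCCCCCCCCCCCOC(=O)c1cccc(O[Si](C)(C)C(C)(C)C)c1OCc1ccccc1 | intermediate
10 | docosyl 2-(benzyloxy)-3-hydroxybenzoate | CCCCCCCCCCCCCCCCCCCCCCOC(=O)c1cccc(O)c1OCc1ccccc1 | intermediate
11 | Gentiside J, docosyl 2,3-dihydroxybenzoate | CCCCCCCCCCCCCCCCCCCCCCOC(=O)c1cccc(O)c1O | target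

Total step count: 4
Longest linear sequence: 4 steps (1 to 3 to 9 to 10 to 11)

**Steps most likely to fail**

1. **Step 2.**
   - What may go wrong: O-silylation of the electron-poor pyranone may stay incomplete. The silyl group may pass from the cation to the ylide. The ylide may be acylated by the ester. The sequence may stall at the open-chain stage because the stabilised ylide closes slowly.
   - Fallback (known chemistry, the arene is bought instead of built): it sets out from 2, which is esterified (DCC, DMAP, CH2Cl2, rt) with purchased 2,3-bis(benzyloxy)benzoic acid F1 to give docosyl 2,3-bis(benzyloxy)benzoate F2. Hydrogenolysis of both benzyl ethers (H2, 10% Pd/C, THF/EtOAc) comes back to the route at 11.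

2. **Step 1.**
   - What may go wrong: O-to-N acyl migration in the carbodiimide-activated acid may compete. Acyl transfer may be slow because the fatty alcohol dissolves poorly. The nucleophilic catalyst may add to the pyranone ring.
   - Fallback (reversed polarity, the carboxylate as nucleophile and the C-O bond made at the alkyl carbon): it sets out from 2, which is mesylated (MsCl, Et3N, CH2Cl2, 0 °C) to docosyl methanesulfonate F3. SN2 alkylation of the caesium carboxylate of 1 with it (Cs2CO3, DMF, 60 °C) comes back to the route at 3.

3. **Step 4.**
   - What may go wrong: the hydrogenolysis may stall when the waxy substrate or product deposits on the catalyst. The freed catechol may oxidise in air while the catalyst is filtered off.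
   - Fallback (Lewis-acid ether cleavage in place of hydrogenolysis): it sets out from 10, which is treated with BCl3 and pentamethylbenzene as benzyl-cation scavenger (CH2Cl2, -78 °C, then methanol and water). This method is known to spare esters. It comes back to the route at 11 without any new compound on the way.

**Further compounds**
F1 | step 2 | 2,3-bis(benzyloxy)benzoic acid | OC(=O)c1cccc(OCc2ccccc2)c1OCc1ccccc1
F2 | step 2 | docosyl 2,3-bis(benzyloxy)benzoate | CCCCCCCCCCCCCCCCCCCCCCOC(=O)c1cccc(OCc2ccccc2)c1OCc1ccccc1
F3 | step 1 | docosyl methanesulfonate | CCCCCCCCCCCCCCCCCCCCCCOS(C)(=O)=O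
F0 | step 4 | none | none
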